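**Strategy.** Ring A (C1–C5, C10) is traced back to the cyclopentanone ring of the cheap (S)-bicyclic enedione 1: the C3 oxygen is its saturated carbonyl, the quaternary C5 with its methyl group is its stereocentre, and only the methine C4 with its methyl group is missing. The key step inserts this CH(CH3) unit into the C3–C5 bond by a β-oxido carbenoid 1,2-shift of C5, enlarging the five-membered ring to ring A and leaving a C3–C4 enolate whose protonation sets C4. The precursor is the dienol ether of 1. Ring B is then completed by C7 alkylation with a lactate triflate, dehydrogenation and hydroxyl-directed hydrogenation; the angelate comes last.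

Key step: step 2

Remark: atoms are numbered as in eremophilanes (ring A: C1–C5 and C10; ring B: C5–C10; C3 carries the ester oxygen, C4 and C5 the methyl groups, C8 the ketone, C7 the propanoate α-carbon C11). β is the face of the C5 methyl group. The target is read as the angelate, the (Z)-2-methylbut-2-enoate, with O3, both methyl groups and H10 all β, and C11 (R).

Step 1
Reactants: 1 (S)-7a-methyl-2,3,7,7a-tetrahydro-1H-indene-1,5(6H)-dione; 2 triethyl orthoformate
Product: 3 (S)-5-ethoxy-7a-methyl-2,6,7,7a-tetrahydro-1H-inden-1-one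
Conditions: HC(OEt)3, EtOH, p-TsOH (cat.), 20 °C; Et3N quench
Reagents that add atoms: triethyl orthoformate, CCOC(OCC)OCC
Why: Acid-catalysed enol etherification with an orthoformate should occur only at the conjugated C8 carbonyl (extended dienol ether, as in the 3-enol-ether protection of 4-ene-3-ketones) and leave the neopentyl C3 cyclopentanone free, so that ring B is inert to the organolithium reagents of step 2; no stereocentre is formed.

Step 2
Reactants: 3 (S)-5-ethoxy-7a-methyl-2,6,7,7a-tetrahydro-1H-inden-1-one; 4 1,1-dibromoethane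
Product: 8 (1R,8aR)-6-ethoxy-1,8a-dimethyl-3,7,8,8a-tetrahydronaphthalen-2(1H)-one, via dibromo alkoxide 5 (not isolated), via β-oxido carbenoid 6 (not isolated), via lithium enolate 7 (not isolated)
Conditions: 4, LiN(i-Pr)2, THF/Et2O, −105 °C; 3, −95 °C; n-BuLi, −95 → −20 °C; inverse quench into AcOH, THF, −78 °C
Reagents that add atoms: 1,1-dibromoethane, CC(Br)Br
Why: 1,1-Dibromoethyllithium adds to the C3 ketone to give alkoxide 5 (the configuration at C3 is immaterial, since C3 returns to a carbonyl), and bromine–lithium exchange gives carbenoid 6, in which the alkoxide pushes a ring carbon onto the carbenoid carbon C4 with loss of LiBr. The closest known reaction type is the β-oxido carbenoid one-carbon homologation of cyclic ketones, a base-mediated relative of the Tiffeneau–Demjanov and semipinacol rearrangements. No ring is closed by cyclisation: the five-membered ring becomes ring A by the 1,2-shift, and C5 migrates with retention, so the stereocentre of 1 is kept. The selectivity needed is migration of the fully substituted C5 and not of the C2 methylene, which places C4 between C3 and C5; it should follow from the higher migratory aptitude of the more substituted, electron-richer carbon toward the electrophilic carbenoid centre. The shift delivers the C3–C4 enolate 7 regiospecifically, and its kinetic protonation from the α face, anti to the adjacent axial C5 methyl group, sets the new C4 stereocentre with its methyl group β (cis to the C5 methyl). The dienol ether keeps the ring-B carbonyl out of reach of both organolithium reagents.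

Step 3
Reactants: 8 (1R,8aR)-6-ethoxy-1,8a-dimethyl-3,7,8,8a-tetrahydronaphthalen-2(1H)-one; 9 water
Product: 11 (4aR,5R,6S)-6-hydroxy-4a,5-dimethyl-4,4a,5,6,7,8-hexahydronaphthalen-2(3H)-one, via hydroxy dienol ether 10 (not isolated)
Conditions: LiBH(s-Bu)3, THF, −78 °C; then 1 M HCl, THF/H2O, 20 °C
Reagents that add atoms: water, O
Why: The bulky hydride should attack the C3 ketone along the equatorial α-face trajectory because the axial β-face trajectory is blocked by the syn-axial C5 methyl group, which gives the axial 3β-alcohol (substrate-controlled ketone reduction), and aqueous acid then hydrolyses the dienol ether to the conjugated C9=C10 enone.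

Step 4
Reactants: 11 (4aR,5R,6S)-6-hydroxy-4a,5-dimethyl-4,4a,5,6,7,8-hexahydronaphthalen-2(3H)-one; 12 tert-butyldimethylsilyl triflate
Product: 13 (4aR,5R,6S)-6-(tert-butyldimethylsilyloxy)-4a,5-dimethyl-4,4a,5,6,7,8-hexahydronaphthalen-2(3H)-one
Conditions: TBSOTf, 2,6-lutidine, CH2Cl2, −78 → 0 °C
Reagents that add atoms: tert-butyldimethylsilyl triflate, CC(C)(C)[Si](C)(C)OS(=O)(=O)C(F)(F)F
Why: A silyl triflate with a hindered base silylates the hindered axial secondary alcohol (standard silyl ether protection), which is needed for the enolate chemistry of step 6.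

Step 5
Reactants: 14 methyl (R)-lactate; 15 triflic anhydride
Product: 16 methyl (R)-2-(trifluoromethylsulfonyloxy)propanoate
Conditions: Tf2O, 2,6-lutidine, CH2Cl2, −78 → 0 °C; used at once
Reagents that add atoms: triflic anhydride, O=S(=O)(OS(=O)(=O)C(F)(F)F)C(F)(F)F
Why: O-Sulfonylation of the lactate occurs at oxygen with retention at carbon and gives the configurationally defined electrophile.

Step 6
Reactants: 13 (4aR,5R,6S)-6-(tert-butyldimethylsilyloxy)-4a,5-dimethyl-4,4a,5,6,7,8-hexahydronaphthalen-2(3H)-one; 16 methyl (R)-2-(trifluoromethylsulfonyloxy)propanoate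
Product: 18 methyl (2R)-2-[(7S,8R,8aR)-7-(tert-butyldimethylsilyloxy)-8,8a-dimethyl-3-oxo-1,2,3,5,6,7,8,8a-octahydronaphthalen-2-yl]propanoate (both C7 epimers), via lithium dienolate 17 (not isolated)
Conditions: LiN(i-Pr)2, THF, −78 °C; then 16, −78 → −40 °C
Reagents that add atoms: methyl (R)-2-(trifluoromethylsulfonyloxy)propanoate, C[C@@H](OS(=O)(=O)C(F)(F)F)C(=O)OC
Why: Kinetic deprotonation of the enone at the α' carbon C7 gives the cross-conjugated dienolate 17, whose SN2 alkylation by the secondary α-triflyloxy ester proceeds with inversion and sets C11 as (R); the C7 configuration is immaterial because C7 becomes sp2 in step 7.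

Step 7
Reactants: 18 methyl (2R)-2-[(7S,8R,8aR)-7-(tert-butyldimethylsilyloxy)-8,8a-dimethyl-3-oxo-1,2,3,5,6,7,8,8a-octahydronaphthalen-2-yl]propanoate
Product: 19 methyl (2R)-2-[(7S,8R,8aR)-7-(tert-butyldimethylsilyloxy)-8,8a-dimethyl-3-oxo-3,5,6,7,8,8a-hexahydronaphthalen-2-yl]propanoate
Conditions: DDQ, 1,4-dioxane, 100 °C
Reagents that add atoms: none
Why: DDQ dehydrogenation of an enone to the cross-conjugated dienone (as for steroidal 4-en-3-ones to 1,4-dien-3-ones) runs through the C7–C8 dienol and hydride abstraction from C6; the C11 hydrogen, α to the ester, is a poor hydride donor, so the ring double bond C6=C7 and not an exocyclic one should form and C11 stays untouched.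

Step 8
Reactants: 19 methyl (2R)-2-[(7S,8R,8aR)-7-(tert-butyldimethylsilyloxy)-8,8a-dimethyl-3-oxo-3,5,6,7,8,8a-hexahydronaphthalen-2-yl]propanoate
Product: 20 methyl (2R)-2-[(7S,8R,8aR)-7-hydroxy-8,8a-dimethyl-3-oxo-3,5,6,7,8,8a-hexahydronaphthalen-2-yl]propanoate
Conditions: HF·pyridine, THF, 0 → 20 °C
Reagents that add atoms: none
Why: Fluoride cleavage of the silyl ether under buffered acidic conditions frees the 3β-hydroxyl group without touching the dienone or the base-sensitive C11 centre.

Step 9
Reactants: 20 methyl (2R)-2-[(7S,8R,8aR)-7-hydroxy-8,8a-dimethyl-3-oxo-3,5,6,7,8,8a-hexahydronaphthalen-2-yl]propanoate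
Product: 21 methyl (2R)-2-[(4aR,7S,8R,8aR)-7-hydroxy-8,8a-dimethyl-3-oxo-3,4,4a,5,6,7,8,8a-octahydronaphthalen-2-yl]propanoate
Conditions: [Ir(cod)(PCy3)(py)]PF6 (5 mol %), H2 (1 atm), CH2Cl2, 20 °C
Reagents that add atoms: none
Why: In this hydroxyl-directed homogeneous hydrogenation the cationic iridium catalyst binds the axial 3β-hydroxyl group and delivers H2 to the β face of the C9=C10 double bond, which sets C10 with H β (cis ring fusion), while the hindered C6=C7 double bond, out of reach of the hydroxyl group, should stay.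

Step 10
Reactants: 21 methyl (2R)-2-[(4aR,7S,8R,8aR)-7-hydroxy-8,8a-dimethyl-3-oxo-3,4,4a,5,6,7,8,8a-octahydronaphthalen-2-yl]propanoate; 22 angelic acid
Product: 23 methyl (2R)-2-[(4aR,7S,8R,8aR)-8,8a-dimethyl-7-{[(Z)-2-methylbut-2-enoyl]oxy}-3-oxo-3,4,4a,5,6,7,8,8a-octahydronaphthalen-2-yl]propanoate (CNP0323033.1)
Conditions: 22, 2,4,6-trichlorobenzoyl chloride, Et3N, toluene, 20 °C; then 21, 75 °C
Reagents that add atoms: angelic acid, C/C=C(/C)C(=O)O
Why: Yamaguchi esterification through the mixed anhydride, run without a nucleophilic amine catalyst, acylates the secondary alcohol with retention at C3 and should keep the (Z) geometry of the angelate.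

**Compound list**
1 | (S)-7a-methyl-2,3,7,7a-tetrahydro-1H-indene-1,5(6H)-dione | O=C1CC[C@]2(C)C(=O)CCC2=C1 | starting material
2 | triethyl orthoformate | CCOC(OCC)OCC | starting material
3 | (S)-5-ethoxy-7a-methyl-2,6,7,7a-tetrahydro-1H-inden-1-one | CCOC1=CC2=CCC(=O)[C@@]2(C)CC1 | intermediate
4 | 1,1-dibromoethane | CC(Br)Br | starting material
5 | dibromo alkoxide: lithium alkoxide from addition of 1,1-dibromoethyllithium to C3 of 3 (O β, expected) | CCOC1=CC2=CC[C@@](O[Li])(C(C)(Br)Br)[C@@]2(C)CC1 | intermediate (not isolated)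
6 | β-oxido carbenoid (C4 bears Li, Br and CH3; C4 not defined) | CCOC1=CC2=CC[C@@](O[Li])(C(C)([Li])Br)[C@@]2(C)CC1 | intermediate (not isolated)
7 | lithium enolate (C3–C4) of the ring-enlarged ketone | CCOC1=CC2=CCC(O[Li])=C(C)[C@@]2(C)CC1 | intermediate (not isolated)
8 | (1R,8aR)-6-ethoxy-1,8a-dimethyl-3,7,8,8a-tetrahydronaphthalen-2(1H)-one (4β-methyl C3 ketone) | CCOC1=CC2=CCC(=O)[C@H](C)[C@@]2(C)CC1 | intermediate
9 | water | O | starting material
10 | hydroxy dienol ether (3β-hydroxy derivative of 8) | CCOC1=CC2=CC[C@H](O)[C@H](C)[C@@]2(C)CC1 | intermediate (not isolated)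
11 | (4aR,5R,6S)-6-hydroxy-4a,5-dimethyl-4,4a,5,6,7,8-hexahydronaphthalen-2(3H)-one | O[C@H]1CCC2=CC(=O)CC[C@]2(C)[C@H]1C | intermediate
12 | tert-butyldimethylsilyl triflate | CC(C)(C)[Si](C)(C)OS(=O)(=O)C(F)(F)F | starting material
13 | (4aR,5R,6S)-6-(tert-butyldimethylsilyloxy)-4a,5-dimethyl-4,4a,5,6,7,8-hexahydronaphthalen-2(3H)-one | CC(C)(C)[Si](C)(C)O[C@H]1CCC2=CC(=O)CC[C@]2(C)[C@H]1C | intermediate
14 | methyl (R)-lactate | C[C@@H](O)C(=O)OC | starting material
15 | triflic anhydride | O=S(=O)(OS(=O)(=O)C(F)(F)F)C(F)(F)F | starting material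
16 | methyl (R)-2-(trifluoromethylsulfonyloxy)propanoate | C[C@@H](OS(=O)(=O)C(F)(F)F)C(=O)OC | intermediate
17 | lithium dienolate (C7–C8) of 13 | CC(C)(C)[Si](C)(C)O[C@H]1CCC2=CC(O[Li])=CC[C@]2(C)[C@H]1C | intermediate (not isolated)
18 | methyl (2R)-2-[(7S,8R,8aR)-7-(tert-butyldimethylsilyloxy)-8,8a-dimethyl-3-oxo-1,2,3,5,6,7,8,8a-octahydronaphthalen-2-yl]propanoate (both C7 epimers) | CC(C)(C)[Si](C)(C)O[C@H]1CCC2=CC(=O)C([C@@H](C)C(=O)OC)C[C@]2(C)[C@H]1C | intermediate
19 | methyl (2R)-2-[(7S,8R,8aR)-7-(tert-butyldimethylsilyloxy)-8,8a-dimethyl-3-oxo-3,5,6,7,8,8a-hexahydronaphthalen-2-yl]propanoate | CC(C)(C)[Si](C)(C)O[C@H]1CCC2=CC(=O)C([C@@H](C)C(=O)OC)=C[C@]2(C)[C@H]1C | intermediate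
20 | methyl (2R)-2-[(7S,8R,8aR)-7-hydroxy-8,8a-dimethyl-3-oxo-3,5,6,7,8,8a-hexahydronaphthalen-2-yl]propanoate | O[C@H]1CCC2=CC(=O)C([C@@H](C)C(=O)OC)=C[C@]2(C)[C@H]1C | intermediate
21 | methyl (2R)-2-[(4aR,7S,8R,8aR)-7-hydroxy-8,8a-dimethyl-3-oxo-3,4,4a,5,6,7,8,8a-octahydronaphthalen-2-yl]propanoate | O[C@H]1CC[C@@H]2CC(=O)C([C@@H](C)C(=O)OC)=C[C@]2(C)[C@H]1C | intermediate
22 | angelic acid, (Z)-2-methylbut-2-enoic acid | C/C=C(/C)C(=O)O | starting material
23 | CNP0323033.1, methyl (2R)-2-[(4aR,7S,8R,8aR)-8,8a-dimethyl-7-{[(Z)-2-methylbut-2-enoyl]oxy}-3-oxo-3,4,4a,5,6,7,8,8a-octahydronaphthalen-2-yl]propanoate | C/C=C(/C)C(=O)O[C@H]1CC[C@@H]2CC(=O)C([C@@H](C)C(=O)OC)=C[C@]2(C)[C@H]1C | target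

**Step count.** Total: 10 steps. Longest linear sequence: 9 steps (steps 1–4 and 6–10).

**Steps most likely to fail**

1. Step 2. The carbenoid reagent may enolise the hindered, doubly activated C3 ketone instead of adding to it, or the C2 methylene may migrate in place of C5, which would give the wrong ring-enlarged ketone. Fallback, from 3 back to 11: CeCl3-mediated addition of 1-ethoxyvinyllithium to C3 from the α face should give the 1-ethoxyvinyl carbinol F1. Dilute HCl hydrolyses both enol ethers to the α-hydroxy methyl ketone F2. Chelation-controlled reduction with Zn(BH4)2 (hydride anti to C5 in the Cram chelate) gives the diol F3. MsCl and Et3N sulfonylate only the secondary hydroxyl to the mesylate F4. AlEt3 in CH2Cl2 at −78 °C triggers the stereospecific semipinacol shift of C5 anti to the mesylate, with inversion at C4, to the 4β-methyl dione F5. LiBH(s-Bu)3 at −78 °C then reduces only the saturated C3 ketone and gives 11.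

2. Step 6. Proton transfer from the acidic α-position of the triflate to the basic dienolate, or elimination of triflate, may outrun substitution. Fallback, from 13 back to 18: LiN(i-Pr)2 then Me3SiCl gives the silyl dienol ether F6. Iridium-catalysed branched allylic alkylation with (E)-but-2-enyl methyl carbonate ([Ir(cod)Cl]2, chiral phosphoramidite, CsF, ZnF2), with the ligand enantiomer chosen for the required C11 configuration, gives the but-3-en-2-yl enone F7. Ozonolysis of the terminal vinyl group (dye end point, Me2S) gives the aldehyde F8. Pinnick oxidation (NaClO2, NaH2PO4, 2-methyl-2-butene) gives the acid F9, and Me3SiCHN2 in MeOH gives 18.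

3. Step 9. Chemoselectivity may be lost if the catalyst also reduces the C6=C7 double bond (for example under direction by the ester carbonyl), or hydrogen delivery may be slow. Fallback, from 18 back to 21: HF·pyridine gives the hydroxy enone F10. The same directed hydrogenation, now with a single C=C bond, gives the cis-fused ketone F11. Me3SiOTf and Et3N give the more substituted silyl enol ether, silylated also at O3, F12. Saegusa–Ito oxidation with Pd(OAc)2 in MeCN, with loss of the 3-O-silyl group on mild acidic work-up, gives 21.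

**Further compounds**
F1 | step 2 | (7aS)-5-ethoxy-1-(1-ethoxyvinyl)-7a-methyl-2,6,7,7a-tetrahydro-1H-inden-1-ol, hydroxyl cis to the 7a-methyl group | CCOC1=CC2=CC[C@@](O)(C(=C)OCC)[C@@]2(C)CC1
F2 | step 2 | (7aS)-1-acetyl-1-hydroxy-7a-methyl-1,2,3,6,7,7a-hexahydro-5H-inden-5-one, hydroxyl cis to the 7a-methyl group | O=C1C=C2CC[C@@](O)(C(C)=O)[C@@]2(C)CC1
F3 | step 2 | diol from chelation-controlled reduction of F2 (1-hydroxy-1-(1-hydroxyethyl) compound) | O=C1C=C2CC[C@@](O)([C@@H](C)O)[C@@]2(C)CC1
F4 | step 2 | secondary mesylate of F3 | O=C1C=C2CC[C@@](O)([C@@H](C)OS(C)(=O)=O)[C@@]2(C)CC1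
F5 | step 2 | (4aR,5R)-4a,5-dimethyl-4,4a,7,8-tetrahydronaphthalene-2,6(3H,5H)-dione | O=C1C=C2CCC(=O)[C@H](C)[C@@]2(C)CC1
F6 | step 6 | trimethylsilyl dienol ether (C7–C8) of 13 | CC(C)(C)[Si](C)(C)O[C@H]1CCC2=CC(O[Si](C)(C)C)=CC[C@]2(C)[C@H]1C
F7 | step 6 | 7-(but-3-en-2-yl) derivative of 13, C11 configured as in the target, both C7 epimers | CC(C)(C)[Si](C)(C)O[C@H]1CCC2=CC(=O)C([C@@H](C)C=C)C[C@]2(C)[C@H]1C
F8 | step 6 | aldehyde from ozonolysis of F7 | CC(C)(C)[Si](C)(C)O[C@H]1CCC2=CC(=O)C([C@@H](C)C=O)C[C@]2(C)[C@H]1C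
F9 | step 6 | carboxylic acid corresponding to 18 | CC(C)(C)[Si](C)(C)O[C@H]1CCC2=CC(=O)C([C@@H](C)C(=O)O)C[C@]2(C)[C@H]1C
F10 | step 9 | methyl (2R)-2-[(7S,8R,8aR)-7-hydroxy-8,8a-dimethyl-3-oxo-1,2,3,5,6,7,8,8a-octahydronaphthalen-2-yl]propanoate, both C7 epimers | O[C@H]1CCC2=CC(=O)C([C@@H](C)C(=O)OC)C[C@]2(C)[C@H]1C
F11 | step 9 | cis-fused (10β-H) saturated ketone from F10, both C7 epimers | O[C@H]1CC[C@@H]2CC(=O)C([C@@H](C)C(=O)OC)C[C@]2(C)[C@H]1C
F12 | step 9 | C7–C8 trimethylsilyl enol ether and 3-O-trimethylsilyl ether of F11 | C[Si](C)(C)O[C@H]1CC[C@@H]2CC(O[Si](C)(C)C)=C([C@@H](C)C(=O)OC)C[C@]2(C)[C@H]1C
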